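Ring C is treated as a masked para-dioxygenated benzene: oxygen on C3' and C6', carbon arms only on C1' (the C11 methylene) and C4' (CH2O), hydrogen on C2' and C5'. This pattern results when a 4-(alk-1-en-2-yl)-4-oxy-2-alkylcyclobutenone is heated: the strained ring unzips to a ketene conjugated with two C=C bonds, and the ketene carbon (future C3') joins the far end of the propenyl group (future C2'), so ring C and its substitution pattern arise in one operation. The precursor is a squarate-derived 4-silyloxycyclobutenone carrying the protected oxymethyl group at C2 and, at C4, a propenyl unit whose attached carbon was the lactone carbonyl of sclareolide. Dearomatisation, face-selective epoxidation, directed reduction and acylation complete the route.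

Key step: step 8

Remarks on the chemistry (assumptions)
- Locants and abbreviations: ring C is numbered C1' (bears the C11 methylene), C2', C3', C4' (bears CH2O), C5', C6'; Dr = (1S,4aS,8aS)-5,5,8a-trimethyl-2-methylidenedecahydronaphthalen-1-yl; PMB = 4-methoxybenzyl; PMBOCH2 = [(4-methoxybenzyl)oxy]methyl; TBS = tert-butyldimethylsilyl.
- The carbinol carbon of cyclobutenones 13 to 16 forms as both epimers and is drawn without configuration; it becomes the sp2 carbon C6' in step 8.
- The oxymethyl arm is carried as a PMB ether, because an α-silyloxymethyllithium would isomerise by O-to-C silyl shift (retro-Brook) before it could add to the squarate.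
- The carbinol oxygen is silylated so that the hydroquinone emerges with C6'–O capped and C3'–OH free; this decides beforehand that C3' becomes the ketal and C6' the ketone.
- An isopropoxy group on the cyclobutenedione dictates which carbonyl accepts the alkenyllithium and is excised afterwards (step 7); a 3-monosubstituted cyclobutenedione would leave that choice to a small steric bias.
- The absolute sense of induction in steps 12 and 16 is not assigned in advance; in both cases either pseudo-enantiomeric alkaloid derivative is available.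

Step 1
Reactants: 1 (+)-sclareolide
Product: 2 1-[(1R,2R,4aS,8aS)-2-hydroxy-2,5,5,8a-tetramethyldecahydronaphthalen-1-yl]propan-2-one
Conditions: MeLi (1.1 equiv), THF, −78 °C; then H2O
Reagents that add atoms: methyllithium, [Li]C
Why: Nucleophilic acyl addition to the lactone: at −78 °C the tetrahedral lithium hemiketal should persist until the quench, so only one methyl group is delivered and the ketone is released on work-up, with C5, C8, C9 and C10 untouched.

Step 2
Reactants: 2 the hydroxy ketone
Product: 3 1-[(1S,4aS,8aS)-5,5,8a-trimethyl-2-methylidenedecahydronaphthalen-1-yl]propan-2-one (1-Dr-propan-2-one)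
Conditions: SOCl2, pyridine, CH2Cl2, −78 °C; AgNO3–SiO2 chromatography
Reagents that add atoms: none
Why: E2 dehydration through the chlorosulfite: the 8α C–O bond is equatorial and has no ring C–H antiperiplanar to it, so a C17 methyl hydrogen is removed and the exocyclic alkene should dominate, ring-alkene isomers being removed on the silver-loaded silica.

Step 3
Reactants: 3 1-Dr-propan-2-one
Product: 4 N'-(1-Dr-propan-2-ylidene)-2,4,6-triisopropylbenzenesulfonohydrazide
Conditions: 2,4,6-(i-Pr)3C6H2SO2NHNH2, THF, cat. pyridinium p-toluenesulfonate, rt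
Reagents that add atoms: 2,4,6-triisopropylbenzenesulfonohydrazide, NNS(=O)(=O)c1c(C(C)C)cc(C(C)C)cc1C(C)C
Why: Condensation of the unhindered methyl ketone gives the sulfonylhydrazone needed for the Shapiro reaction, the triisopropylphenyl group preventing ortho-lithiation of the aryl ring later.

Step 4
Reactants: 5 4-methoxybenzyl alcohol; 6 tributyl(iodomethyl)stannane
Product: 7 tributyl{[(4-methoxybenzyl)oxy]methyl}stannane
Conditions: NaH, THF/DMF, 0 °C to rt
Reagents that add atoms: none
Why: Williamson ether synthesis, the sodium alkoxide displacing iodide from the primary iodomethyl carbon by SN2.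

Step 5
Reactants: 7 the alkoxymethylstannane; 8 diisopropyl squarate
Product: 11 3-isopropoxy-4-(PMBOCH2)cyclobut-3-ene-1,2-dione, via alkoxymethyllithium 9 (not isolated), via lithium alkoxide adduct 10 (not isolated)
Conditions: n-BuLi, THF, −78 °C; add 8, −78 °C; then (CF3CO)2O, −78 °C; H2O
Reagents that add atoms: water, O
Why: Tin–lithium exchange gives the α-alkoxymethyllithium 9, which adds 1,2 to one carbonyl of the symmetrical squarate, and trifluoroacetylation of alkoxide 10 followed by water causes ionisation assisted by the vinylogous isopropoxy group and hydrolysis to the dione (the standard squarate to 3-alkoxy-4-alkylcyclobutenedione sequence).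

Step 6
Reactants: 4 the trisylhydrazone; 11 the isopropoxy dione
Product: 14 4-(3-Dr-prop-1-en-2-yl)-3-isopropoxy-2-(PMBOCH2)-4-(TBSO)cyclobut-2-en-1-one, via alkenyllithium 12 (not isolated), via lithium alkoxide 13 (not isolated)
Conditions: 4, n-BuLi (2.05 equiv), THF, −78 to 0 °C; recool to −78 °C, add 11; then t-BuMe2SiOTf, −78 to −20 °C
Reagents that add atoms: tert-butyldimethylsilyl trifluoromethanesulfonate, CC(C)(C)[Si](C)(C)OS(=O)(=O)C(F)(F)F
Why: Shapiro reaction: the hydrazone dianion forms at the methyl group and loses sulfinate and N2 to give 2-lithioalkene 12, which adds 1,2 to the ketone-like carbonyl of 11 (the one next to the isopropoxy-bearing carbon, the other being deactivated as a vinylogous ester), and the tertiary alkoxide is silylated in the flask; the new carbinol centre forms as both epimers, which does not matter.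

Step 7
Reactants: 14 the isopropoxy cyclobutenone
Product: 16 4-(3-Dr-prop-1-en-2-yl)-2-(PMBOCH2)-4-(TBSO)cyclobut-2-en-1-one, via cyclobutenol 15 (not isolated)
Conditions: i-Bu2AlH, CH2Cl2, −78 °C; then 1 M aq. HCl, THF, 0 °C
Reagents that add atoms: water, O
Why: Hydride adds 1,2 to the vinylogous-ester carbonyl and dilute acid then ionises the allylic alcohol with help from the isopropoxy oxygen and hydrolyses the oxocarbenium ion (a Stork–Danheiser-type 1,3-carbonyl transposition, the same reduction–hydrolysis that converts squarates into semisquarates), so hydrogen replaces the isopropoxy group and the carbonyl ends up between the carbinol carbon and the oxymethyl-bearing carbon.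

Step 8
Reactants: 16 the 4-silyloxycyclobutenone
Product: 19 5-(Dr-methyl)-2-(PMBOCH2)-4-(TBSO)phenol, via dienylketene 17 (not isolated), via cyclohexadienone 18 (not isolated)
Conditions: degassed toluene (0.01 M), 110 °C, Ar
Reagents that add atoms: none
Why: Thermal conrotatory 4π ring opening of the bond between the carbonyl and the carbinol carbon gives dienylketene 17, whose ketene carbon (C3') then closes onto the propenyl terminus (C2') in a 6π disrotatory electrocyclisation to cyclohexa-2,4-dienone 18, and enolisation of the C2' methylene aromatises the ring to 19; this is the Moore rearrangement of 4-alkenyl-4-oxycyclobutenones. Ring C is thus closed in the 6π electrocyclic mode, with C3'–C2' as the only new skeletal bond. No stereocentre is created, and the epimeric carbinol carbon of 16 becomes sp2 (C6'), so both epimers converge. The selectivity required is torquoselectivity: the donor silyloxy group should rotate outward, which places the propenyl group cis to the ketene arm, the only geometry able to cyclise. Regiochemistry is already fixed in 16 by the position of its carbonyl, and the silyl group on the C6' oxygen leaves the C3' phenol as the only free hydroxyl. The neutral, reagent-free conditions should leave the exocyclic C8 alkene, the silyl ether and the PMB ether untouched.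

Step 9
Reactants: 19 the mono-silylated hydroquinone
Product: 20 tert-butyl[4-methoxy-2-(Dr-methyl)-5-(PMBOCH2)phenoxy]dimethylsilane
Conditions: MeI, K2CO3, acetone, 40 °C
Reagents that add atoms: iodomethane, CI
Why: Williamson methylation of the only free phenol (C3'–OH), the hindered aryl silyl ether at C6' being stable to K2CO3 in acetone.

Step 10
Reactants: 20 the aryl silyl ether
Product: 21 4-methoxy-2-(Dr-methyl)-5-(PMBOCH2)phenol
Conditions: n-Bu4NF, AcOH, THF, 0 °C
Reagents that add atoms: none
Why: Fluoride cleaves the aryl Si–O bond (strong Si–F bond, phenoxide leaving group) while the benzyl-type ether is inert, which exposes the C6' phenol alone.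

Step 11
Reactants: 21 the 4-methoxyphenol
Product: 22 4,4-dimethoxy-2-(Dr-methyl)-5-(PMBOCH2)cyclohexa-2,5-dien-1-one
Conditions: PhI(OAc)2, MeOH, 0 °C
Reagents that add atoms: methanol, CO
Why: Oxidative dearomatisation of a 4-methoxyphenol by the trivalent iodine reagent: methanol captures the activated ring at the methoxy-bearing para carbon C3', so the ketone can only arise at C6' and the ketal at C3'.

Step 12
Reactants: 22 the quinone monoketal
Product: 23 (1R,6S)-5,5-dimethoxy-1-(Dr-methyl)-4-(PMBOCH2)-7-oxabicyclo[4.1.0]hept-3-en-2-one (the 1'R,2'S epoxide)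
Conditions: t-BuOOH, N-benzylcinchoninium or N-benzylcinchonidinium chloride (10 mol %; pseudo-enantiomer chosen for the configuration of 23), aq. NaOH, toluene, 0 °C to rt
Reagents that add atoms: tert-butyl hydroperoxide, CC(C)(C)OO
Why: Weitz–Scheffer epoxidation under chiral phase-transfer catalysis: t-BuOO− adds to C2', the only enone β-carbon without a carbon substituent (C4' is blocked by its CH2O arm), and the enolate closes the epoxide, the chosen alkaloid cation paired with the peroxide being expected to select the face that gives the 1'R,2'S epoxide; because the decalin is homochiral the minor epimer is a diastereomer and can be removed.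

Step 13
Reactants: 23 the epoxy ketal PMB ether
Product: 24 (1R,6S)-4-(hydroxymethyl)-5,5-dimethoxy-1-(Dr-methyl)-7-oxabicyclo[4.1.0]hept-3-en-2-one
Conditions: DDQ, CH2Cl2/pH 7 phosphate buffer, 0 °C to rt
Reagents that add atoms: none
Why: Oxidative cleavage of the PMB ether by DDQ (hydride abstraction from the electron-rich benzylic position, then hydrolysis of the oxocarbenium ion) frees the primary alcohol, while enone, epoxide, ketal and exocyclic alkene are not oxidised.

Step 14
Reactants: 24 the epoxy ketal alcohol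
Product: 25 (1R,6S)-4-(hydroxymethyl)-1-(Dr-methyl)-7-oxabicyclo[4.1.0]hept-3-ene-2,5-dione
Conditions: aq. HF (48%), MeCN, 0 °C
Reagents that add atoms: water, O
Why: Acid-catalysed hydrolysis of the dimethyl ketal to the C3' ketone, the α,β-epoxy ketone being deactivated towards acid opening and dilute aqueous HF being too weak to isomerise the exocyclic alkene.

Step 15
Reactants: 25 the epoxy enedione
Product: 26 (1R,5R,6R)-5-hydroxy-4-(hydroxymethyl)-1-(Dr-methyl)-7-oxabicyclo[4.1.0]hept-3-en-2-one
Conditions: NaBH(OAc)3, AcOH, MeCN/THF, −20 °C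
Reagents that add atoms: none
Why: Hydroxyl-directed reduction: the primary alkoxide exchanges onto boron and delivers hydride through a six-membered transition state to C3' only (C6' is out of reach, less electrophilic as a β-alkyl enone carbonyl and flanked by the quaternary C1'), and attack anti to the epoxide oxygen should set the 3'R carbinol cis to the epoxide.

Step 16
Reactants: 26 the epoxy diol; 27 3-hydroxy-3-methylglutaric anhydride
Product: 28 (3S)-3-hydroxy-5-{[(1R,5R,6R)-5-hydroxy-1-(Dr-methyl)-2-oxo-7-oxabicyclo[4.1.0]hept-3-en-4-yl]methoxy}-3-methyl-5-oxopentanoic acid (target)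
Conditions: 27 (1.5 equiv), quinidine or quinine (1.1 equiv; the one that gives the required 3S configuration), toluene, −40 °C; 5% aq. citric acid wash
Reagents that add atoms: none
Why: Alkaloid-mediated desymmetrising alcoholysis of a prochiral glutaric anhydride: the primary allylic hydroxyl, hydrogen-bonded to the quinuclidine nitrogen, opens one of the two enantiotopic carbonyls and so sets the (S) carbinol centre, while the secondary C3' hydroxyl and the tertiary hydroxyl are too hindered to compete.

Compound list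
1 | (+)-sclareolide | C[C@]12CCCC([C@@H]1CC[C@@]3([C@@H]2CC(=O)O3)C)(C)C | starting material
2 | 1-[(1R,2R,4aS,8aS)-2-hydroxy-2,5,5,8a-tetramethyldecahydronaphthalen-1-yl]propan-2-one | C[C@]12CCCC(C)(C)[C@@H]1CC[C@](O)(C)[C@@H]2CC(C)=O | intermediate
3 | 1-[(1S,4aS,8aS)-5,5,8a-trimethyl-2-methylidenedecahydronaphthalen-1-yl]propan-2-one | C=C1CC[C@H]2C(C)(C)CCC[C@]2(C)[C@H]1CC(C)=O | intermediate
4 | N'-(1-Dr-propan-2-ylidene)-2,4,6-triisopropylbenzenesulfonohydrazide | C=C1CC[C@H]2C(C)(C)CCC[C@]2(C)[C@H]1CC(C)=NNS(=O)(=O)c1c(C(C)C)cc(C(C)C)cc1C(C)C | intermediate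
5 | 4-methoxybenzyl alcohol | COc1ccc(CO)cc1 | starting material
6 | tributyl(iodomethyl)stannane | CCCC[Sn](CCCC)(CCCC)CI | starting material
7 | tributyl{[(4-methoxybenzyl)oxy]methyl}stannane | CCCC[Sn](CCCC)(CCCC)COCc1ccc(OC)cc1 | intermediate
8 | diisopropyl squarate | CC(C)OC1=C(OC(C)C)C(=O)C1=O | starting material
9 | [(4-methoxybenzyl)oxy]methyllithium | [Li]COCc1ccc(OC)cc1 | intermediate (not isolated)
10 | lithium 2,3-diisopropoxy-1-(PMBOCH2)-4-oxocyclobut-2-en-1-olate | [Li]OC1(COCc2ccc(OC)cc2)C(=O)C(OC(C)C)=C1OC(C)C | intermediate (not isolated)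
11 | 3-isopropoxy-4-(PMBOCH2)cyclobut-3-ene-1,2-dione | CC(C)OC1=C(COCc2ccc(OC)cc2)C(=O)C1=O | intermediate
12 | (3-Dr-prop-1-en-2-yl)lithium | C=C1CC[C@H]2C(C)(C)CCC[C@]2(C)[C@H]1CC(=C)[Li] | intermediate (not isolated)
13 | lithium 1-(3-Dr-prop-1-en-2-yl)-2-isopropoxy-3-(PMBOCH2)-4-oxocyclobut-2-en-1-olate | C=C1CC[C@H]2C(C)(C)CCC[C@]2(C)[C@H]1CC(=C)C1(O[Li])C(OC(C)C)=C(COCc2ccc(OC)cc2)C1=O | intermediate (not isolated)
14 | 4-(3-Dr-prop-1-en-2-yl)-3-isopropoxy-2-(PMBOCH2)-4-(TBSO)cyclobut-2-en-1-one | C=C1CC[C@H]2C(C)(C)CCC[C@]2(C)[C@H]1CC(=C)C1(O[Si](C)(C)C(C)(C)C)C(OC(C)C)=C(COCc2ccc(OC)cc2)C1=O | intermediate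
15 | 4-(3-Dr-prop-1-en-2-yl)-3-isopropoxy-2-(PMBOCH2)-4-(TBSO)cyclobut-2-en-1-ol | C=C1CC[C@H]2C(C)(C)CCC[C@]2(C)[C@H]1CC(=C)C1(O[Si](C)(C)C(C)(C)C)C(OC(C)C)=C(COCc2ccc(OC)cc2)C1O | intermediate (not isolated)
16 | 4-(3-Dr-prop-1-en-2-yl)-2-(PMBOCH2)-4-(TBSO)cyclobut-2-en-1-one | C=C1CC[C@H]2C(C)(C)CCC[C@]2(C)[C@H]1CC(=C)C1(O[Si](C)(C)C(C)(C)C)C=C(COCc2ccc(OC)cc2)C1=O | intermediate
17 | (3E)-5-(Dr-methyl)-2-(PMBOCH2)-4-(TBSO)hexa-1,3,5-trien-1-one (propenyl cis to the ketene arm) | C=C1CC[C@H]2C(C)(C)CCC[C@]2(C)[C@H]1CC(=C)/C(O[Si](C)(C)C(C)(C)C)=C\C(COCc1ccc(OC)cc1)=C=O | intermediate (not isolated)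
18 | 5-(Dr-methyl)-2-(PMBOCH2)-4-(TBSO)cyclohexa-2,4-dien-1-one | C=C1CC[C@H]2C(C)(C)CCC[C@]2(C)[C@H]1CC1=C(O[Si](C)(C)C(C)(C)C)C=C(COCc2ccc(OC)cc2)C(=O)C1 | intermediate (not isolated)
19 | 5-(Dr-methyl)-2-(PMBOCH2)-4-(TBSO)phenol | C=C1CC[C@H]2C(C)(C)CCC[C@]2(C)[C@H]1Cc1cc(O)c(COCc2ccc(OC)cc2)cc1O[Si](C)(C)C(C)(C)C | intermediate
20 | tert-butyl[4-methoxy-2-(Dr-methyl)-5-(PMBOCH2)phenoxy]dimethylsilane | C=C1CC[C@H]2C(C)(C)CCC[C@]2(C)[C@H]1Cc1cc(OC)c(COCc2ccc(OC)cc2)cc1O[Si](C)(C)C(C)(C)C | intermediate
21 | 4-methoxy-2-(Dr-methyl)-5-(PMBOCH2)phenol | C=C1CC[C@H]2C(C)(C)CCC[C@]2(C)[C@H]1Cc1cc(OC)c(COCc2ccc(OC)cc2)cc1O | intermediate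
22 | 4,4-dimethoxy-2-(Dr-methyl)-5-(PMBOCH2)cyclohexa-2,5-dien-1-one | C=C1CC[C@H]2C(C)(C)CCC[C@]2(C)[C@H]1CC1=CC(OC)(OC)C(COCc2ccc(OC)cc2)=CC1=O | intermediate
23 | (1R,6S)-5,5-dimethoxy-1-(Dr-methyl)-4-(PMBOCH2)-7-oxabicyclo[4.1.0]hept-3-en-2-one | C=C1CC[C@H]2C(C)(C)CCC[C@]2(C)[C@H]1C[C@@]12O[C@@H]1C(OC)(OC)C(COCc1ccc(OC)cc1)=CC2=O | intermediate
24 | (1R,6S)-4-(hydroxymethyl)-5,5-dimethoxy-1-(Dr-methyl)-7-oxabicyclo[4.1.0]hept-3-en-2-one | C=C1CC[C@H]2C(C)(C)CCC[C@]2(C)[C@H]1C[C@@]12O[C@@H]1C(OC)(OC)C(CO)=CC2=O | intermediate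
25 | (1R,6S)-4-(hydroxymethyl)-1-(Dr-methyl)-7-oxabicyclo[4.1.0]hept-3-ene-2,5-dione | C=C1CC[C@H]2C(C)(C)CCC[C@]2(C)[C@H]1C[C@@]12O[C@@H]1C(=O)C(CO)=CC2=O | intermediate
26 | (1R,5R,6R)-5-hydroxy-4-(hydroxymethyl)-1-(Dr-methyl)-7-oxabicyclo[4.1.0]hept-3-en-2-one | C=C1CC[C@H]2C(C)(C)CCC[C@]2(C)[C@H]1C[C@@]12O[C@@H]1[C@H](O)C(CO)=CC2=O | intermediate
27 | 3-hydroxy-3-methylglutaric anhydride | CC1(O)CC(=O)OC(=O)C1 | starting material
28 | (3S)-3-hydroxy-5-{[(1R,5R,6R)-5-hydroxy-1-(Dr-methyl)-2-oxo-7-oxabicyclo[4.1.0]hept-3-en-4-yl]methoxy}-3-methyl-5-oxopentanoic acid | C=C1CC[C@H]2C(C)(C)CCC[C@]2(C)[C@H]1C[C@@]12O[C@@H]1[C@H](O)C(COC(=O)C[C@@](C)(O)CC(=O)O)=CC2=O | target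

Total step count: 16.
Longest linear sequence: 14 steps (steps 1, 2, 3 and 6 to 16, from sclareolide).

Steps most likely to fail

Step 16. The discrimination between the two enantiotopic carbonyls of a 3,3-disubstituted anhydride by a bulky alcohol may be weak, which would give both epimers at the glutarate carbinol. The fallback sets out from 26 and returns at 28. Commercial dimethyl 3-hydroxy-3-methylpentanedioate F1 is hydrolysed at one enantiotopic ester group by pig liver esterase (phosphate buffer, pH 7), a desymmetrisation of established sense, to (3S)-3-hydroxy-5-methoxy-3-methyl-5-oxopentanoic acid F2. Its acid group is esterified with tert-butyl 2,2,2-trichloroacetimidate to 1-tert-butyl 5-methyl (3R)-3-hydroxy-3-methylpentanedioate F3. LiOH in THF/H2O at 0 °C should cleave only the methyl ester, giving (3R)-5-tert-butoxy-3-hydroxy-3-methyl-5-oxopentanoic acid F4. Carbodiimide coupling (EDC·HCl, cat. DMAP, CH2Cl2) to the primary hydroxyl of 26 gives the tert-butyl ester of 28 F5, and CF3CO2H in CH2Cl2 at 0 °C removes the tert-butyl group to give 28. The stereocentre then comes from the enzyme, not from the acylation; the price is a brief acid exposure of the exocyclic alkene at the end.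

Step 12. Facial selection in the peroxide addition may be poor if the catalyst and the homochiral decalin are mismatched. The fallback sets out from 22 and returns at 23: reagent control is given up and 22 is epoxidised with t-BuOOH and the achiral base DBU in THF at 0 °C. Both faces are then attacked, and 23 should form together with (1S,6R)-5,5-dimethoxy-1-(Dr-methyl)-4-(PMBOCH2)-7-oxabicyclo[4.1.0]hept-3-en-2-one F6. The two are diastereomers because of the decalin and are to be separated on silica (preparative HPLC if needed); 23 continues with step 13.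

Step 7. During the acid-mediated transposition the tertiary silyloxy-bearing carbon may ionise, or the strained ring may open, in competition with the alkoxy-assisted ionisation. The fallback removes the isopropoxy groups before the fragments are joined; it sets out from the alkoxide 10 of step 5 and from hydrazone 4 and returns at 16. Alkoxide 10 is not trifluoroacetylated but reduced in the flask with i-Bu2AlH at −78 °C, which after quenching gives 3,4-diisopropoxy-1-(PMBOCH2)cyclobut-3-ene-1,2-diol F7. Dilute HCl expels two molecules of propan-2-ol to give 3-(PMBOCH2)cyclobut-3-ene-1,2-dione F8. Alkenyllithium 12, generated from 4 as in step 6, is expected on steric grounds to add to the carbonyl next to the unsubstituted ring carbon, giving lithium 1-(3-Dr-prop-1-en-2-yl)-3-(PMBOCH2)-4-oxocyclobut-2-en-1-olate F9. Silylation in the flask with t-BuMe2SiOTf then gives 16 directly.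

Further compounds
F1 | step 16 | dimethyl 3-hydroxy-3-methylpentanedioate | COC(=O)CC(C)(O)CC(=O)OC
F2 | step 16 | (3S)-3-hydroxy-5-methoxy-3-methyl-5-oxopentanoic acid | COC(=O)C[C@@](C)(O)CC(=O)O
F3 | step 16 | 1-tert-butyl 5-methyl (3R)-3-hydroxy-3-methylpentanedioate | COC(=O)C[C@@](C)(O)CC(=O)OC(C)(C)C
F4 | step 16 | (3R)-5-tert-butoxy-3-hydroxy-3-methyl-5-oxopentanoic acid | OC(=O)C[C@@](C)(O)CC(=O)OC(C)(C)C
F5 | step 16 | tert-butyl ester of 28 | C=C1CC[C@H]2C(C)(C)CCC[C@]2(C)[C@H]1C[C@@]12O[C@@H]1[C@H](O)C(COC(=O)C[C@@](C)(O)CC(=O)OC(C)(C)C)=CC2=O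
F6 | step 12 | (1S,6R)-5,5-dimethoxy-1-(Dr-methyl)-4-(PMBOCH2)-7-oxabicyclo[4.1.0]hept-3-en-2-one | C=C1CC[C@H]2C(C)(C)CCC[C@]2(C)[C@H]1C[C@]12O[C@H]1C(OC)(OC)C(COCc1ccc(OC)cc1)=CC2=O
F7 | step 7 | 3,4-diisopropoxy-1-(PMBOCH2)cyclobut-3-ene-1,2-diol | OC1C(OC(C)C)=C(OC(C)C)C1(O)COCc1ccc(OC)cc1
F8 | step 7 | 3-(PMBOCH2)cyclobut-3-ene-1,2-dione | O=C1C=C(COCc2ccc(OC)cc2)C1=O
F9 | step 7 | lithium 1-(3-Dr-prop-1-en-2-yl)-3-(PMBOCH2)-4-oxocyclobut-2-en-1-olate | C=C1CC[C@H]2C(C)(C)CCC[C@]2(C)[C@H]1CC(=C)C1(O[Li])C=C(COCc2ccc(OC)cc2)C1=O
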